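A direct plan would reduce 2,3-dimethylcyclopent-2-en-1-one A1 with an oxazaborolidine–borane system to (R)-2,3-dimethylcyclopent-2-en-1-ol A2 and would invert it by Mitsunobu etherification with 4-bromo-3-methylphenol A3 to the (S)-aryl cyclopentenyl ether A4. Aromatic Claisen rearrangement would then give the o-cyclopentenylphenol A5, zinc phenoxide-directed cyclopropanation the monobromo bicyclic phenol A6, and ortho-bromination of A6 the target.
- The Mitsunobu etherification of A2 with A3 would be weak: A2 is a readily ionised secondary allylic alcohol, so SN1, SN2′ and elimination pathways would erode the only source of chirality of the whole plan.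
- The aromatic Claisen rearrangement of A4 to A5 would be weak: it must create the benzylic quaternary carbon at a fully substituted allyl terminus at about 170 °C, where loss of the phenol to a diene and ionisation–recombination compete, and the stereocentre is relayed through three consecutive steps.
- The closing bromination of A6 would be weak: an electrophile and the HBr it can release meet a free phenol next to an acid-labile aryl cyclopropane at the last step.

**Retrosynthetic overview of the new route**

Numbering of the target core: C1 = methyl-bearing cyclopropane carbon, C2 = benzylic quaternary carbon, C3/C4 = ring CH2, C5 = cyclopropane CH, C6 = cyclopropane CH2.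
- Target ⇒ (alkene saturation, O-deacetylation) bicyclo[3.1.0]hex-3-ene 11 ⇒ (key step, bonds C5–C1 and C5–C6) acyclic 1,5-enyne 9, whose alkyne terminus is C5 and whose isopropenyl group is C1=C6.
- Enyne ⇒ (one-carbon homologation of the lactol) dihydrocoumarin 6, whose lactone carbonyl is C4 ⇒ (enantioselective conjugate addition of isopropenyl, bond C2–C1) coumarin 4 ⇒ dibrominated o-hydroxyacetophenone 2.
- Ring order: arene (bought) → temporary lactone → cyclopentene and cyclopropane together in one step; no ring of the bicyclic core exists before the key step.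
- The design has no allylic C–O stereocentre and no thermal sigmatropic step: C2 is set directly as a quaternary carbon and alone controls C1 and C5 in one event. Both bromines go on first, so no electrophile ever meets the aryl cyclopropane.

Key step: step 6

Remark on the chemistry: the sense of induction of the chiral copper catalyst on this lactone cannot be predicted with certainty; it is assumed that one ligand antipode delivers the 4R product and that this would be fixed in an initial screen.

**Route**

Step 1
Reactants: 1 1-(2-hydroxy-4-methylphenyl)ethan-1-one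
Product: 2 1-(3,5-dibromo-2-hydroxy-4-methylphenyl)ethan-1-one
Conditions: Br2 (2.1 equiv), NaOAc, AcOH, 15 °C → rt
Reagents that add atoms: bromine, BrBr
Why: Electrophilic aromatic bromination, in which the hydroxyl group activates exactly the two free positions ortho and para to it (both meta to the acetyl group), so both bromines of the target are placed on a robust ketone before any alkene, alkyne or cyclopropane exists.

Step 2
Reactants: 2 1-(3,5-dibromo-2-hydroxy-4-methylphenyl)ethan-1-one
Product: 4 6,8-dibromo-4,7-dimethyl-2H-chromen-2-one, via aryl phosphoranylideneacetate 3 (not isolated)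
Conditions: Ph3P=C=C=O (1.2 equiv), toluene, reflux
Reagents that add atoms: (triphenylphosphoranylidene)ketene, O=C=C=P(c1ccccc1)(c1ccccc1)c1ccccc1
Why: The acidic phenol adds to the ketenylidene ylide to give the ester-stabilised ylide 3, which closes by intramolecular Wittig olefination onto the ortho acetyl group, so the alkene geometry is fixed by the lactone ring.

Step 3
Reactants: 4 6,8-dibromo-4,7-dimethyl-2H-chromen-2-one
Product: 6 (4R)-6,8-dibromo-4,7-dimethyl-4-(prop-1-en-2-yl)-3,4-dihydro-2H-chromen-2-one, via dimethylaluminium enolate 5 (not isolated)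
Conditions: 2-bromopropene, t-BuLi (2 equiv), Et2O, −78 °C; Me2AlCl, −78 → 0 °C; then Cu(OTf)2 (5 mol %), chiral sulfonate-bearing imidazolinium salt (NHC precursor, 6 mol %), 4, Et2O/toluene, −30 → 0 °C; aq. potassium sodium tartrate
Reagents that add atoms: 2-bromopropene, CC(Br)=C
Why: Proposed new method: the NHC-bound monovalent copper alkenyl formed by Al→Cu transmetalation should add to C4 of the coumarin through a π-complex and a trivalent copper intermediate while the aluminium centre, held by the ligand sulfonate, activates the lactone carbonyl, so that the ligand pocket decides the face at the methyl-bearing carbon and gives 4R; the electron-poor dibromoaryl ester raises the electrophilicity of the trisubstituted acceptor and an alane does not attack the ester carbonyl directly; the closest known reaction types are NHC–copper-catalysed enantioselective conjugate additions of alkenylaluminium reagents to β-substituted cyclic and acyclic enones (quaternary centres) and copper-catalysed Grignard additions to coumarins unsubstituted at C4 (tertiary centres).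

Step 4
Reactants: 6 (4R)-6,8-dibromo-4,7-dimethyl-4-(prop-1-en-2-yl)-3,4-dihydro-2H-chromen-2-one
Product: 8 2,4-dibromo-6-[(3R)-2,3-dimethylhex-1-en-5-yn-3-yl]-3-methylphenol, via lactol 7 (not isolated)
Conditions: i-Bu2AlH (1.1 equiv), CH2Cl2, −78 °C; then MeOH, K2CO3 (3 equiv), dimethyl (1-diazo-2-oxopropyl)phosphonate, −78 °C → rt; aq. NH4Cl
Reagents that add atoms: dimethyl (1-diazo-2-oxopropyl)phosphonate, CC(=O)C(=[N+]=[N-])P(=O)(OC)OC
Why: Partial reduction of the aryl lactone should stop at the aluminium hemiacetal of lactol 7 (the usual chroman-2-ol preparation), and the ring-opened hydroxy aldehyde is homologated in the same pot by the Ohira–Bestmann variant of the Seyferth–Gilbert reaction, which leaves the quaternary centre untouched.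

Step 5
Reactants: 8 2,4-dibromo-6-[(3R)-2,3-dimethylhex-1-en-5-yn-3-yl]-3-methylphenol
Product: 9 2,4-dibromo-6-[(3R)-2,3-dimethylhex-1-en-5-yn-3-yl]-3-methylphenyl acetate
Conditions: Ac2O (1.5 equiv), Et3N, DMAP (5 mol %), CH2Cl2, 0 °C → rt
Reagents that add atoms: acetic anhydride, CC(=O)OC(C)=O
Why: DMAP-catalysed O-acetylation of the acidic, hindered phenol removes the phenol oxygen as a nucleophile for the gold step and enlarges the ortho substituent of the arene.

Step 6
Reactants: 9 2,4-dibromo-6-[(3R)-2,3-dimethylhex-1-en-5-yn-3-yl]-3-methylphenyl acetate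
Product: 11 2,4-dibromo-6-[(1S,2R,5S)-1,2-dimethylbicyclo[3.1.0]hex-3-en-2-yl]-3-methylphenyl acetate, via cyclopropyl gold carbene 10 (not isolated)
Conditions: Ph3PAuNTf2 (2 mol %), dry CH2Cl2, 0 °C → rt
Reagents that add atoms: none
Why: The cationic monovalent gold complex would bind the terminal alkyne of 9, the 1,1-disubstituted alkene would attack its terminal carbon in a 5-endo-dig fashion to give the cyclopropyl gold carbene 10, and a 1,2-hydride shift from C3 followed by loss of gold would release the alkene C3=C4 of 11. The closest known reaction type is the gold-catalysed cycloisomerization of 1,5-enynes to bicyclo[3.1.0]hex-2-enes, which accepts 1,1-disubstituted alkene partners. The cyclopentene ring closes by 5-endo-dig formation of C5–C1 and the cyclopropane by the 3-exo bond C5–C6, both from the same alkyne carbon, so C1 and C5 are necessarily cis-fused. Their configuration relative to C2 is decided by the alkene face that is attacked: in the folded transition state the propargylic carbon C3 must stand above the alkene plane, one remaining C2 substituent lies next to the =CH2 terminus and the other next to the vinylic methyl, and the bulky 2-acetoxy-3,5-dibromo-4-methylphenyl group is expected to avoid the 1,2-allylic clash with that methyl and take the =CH2 side, which places it cis to C6 as in the target. The step needs this face selectivity and carbocyclization in preference to heteroatom or arene participation: the acetate masks the phenol oxygen, and the electron-poor arene, whose only free position is flanked by bromine and the quaternary carbon, should neither attack nor migrate. The geminal substitution at C2 holds alkyne and alkene together and should make the closure fast at or below room temperature.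

Step 7
Reactants: 11 2,4-dibromo-6-[(1S,2R,5S)-1,2-dimethylbicyclo[3.1.0]hex-3-en-2-yl]-3-methylphenyl acetate
Product: 13 2,4-dibromo-6-[(1S,2R,5R)-1,2-dimethylbicyclo[3.1.0]hexan-2-yl]-3-methylphenol, via phenol 12 (not isolated)
Conditions: N2H4·H2O (15 equiv), EtOH, rt; then CuSO4·5H2O (1 mol %), air, rt
Reagents that add atoms: none
Why: Hydrazinolysis of the aryl acetate first frees phenol 12, and diimide made by copper-catalysed aerobic oxidation of the excess hydrazine then adds H2 suprafacially to the strained cis-disubstituted ring alkene without a metal hydride or metal surface that could cleave the aryl bromides or the cyclopropane; no stereocentre is formed or changed (the C5 descriptor switches from S to R only because the CIP priorities change).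

**Compound list**

1 | 1-(2-hydroxy-4-methylphenyl)ethan-1-one | CC(=O)c1ccc(C)cc1O | starting material
2 | 1-(3,5-dibromo-2-hydroxy-4-methylphenyl)ethan-1-one | CC(=O)c1cc(Br)c(C)c(Br)c1O | intermediate
3 | 2-acetyl-4,6-dibromo-5-methylphenyl (triphenyl-λ5-phosphanylidene)acetate, formed in the flask | CC(=O)c1cc(Br)c(C)c(Br)c1OC(=O)C=P(c1ccccc1)(c1ccccc1)c1ccccc1 | intermediate
4 | 6,8-dibromo-4,7-dimethyl-2H-chromen-2-one | CC1=CC(=O)Oc2c(Br)c(C)c(Br)cc12 | intermediate
5 | {[(4R)-6,8-dibromo-4,7-dimethyl-4-(prop-1-en-2-yl)-4H-chromen-2-yl]oxy}dimethylaluminium, formed in the flask | C[Al](C)OC1=C[C@](C)(C(C)=C)c2cc(Br)c(C)c(Br)c2O1 | intermediate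
6 | (4R)-6,8-dibromo-4,7-dimethyl-4-(prop-1-en-2-yl)-3,4-dihydro-2H-chromen-2-one | O=C1C[C@](C)(C(C)=C)c2cc(Br)c(C)c(Br)c2O1 | intermediate
7 | (4R)-6,8-dibromo-4,7-dimethyl-4-(prop-1-en-2-yl)-3,4-dihydro-2H-chromen-2-ol, both C2 epimers, present as its aluminium alkoxide, formed in the flask | OC1C[C@](C)(C(C)=C)c2cc(Br)c(C)c(Br)c2O1 | intermediate
8 | 2,4-dibromo-6-[(3R)-2,3-dimethylhex-1-en-5-yn-3-yl]-3-methylphenol | Oc1c(Br)c(C)c(Br)cc1[C@](C(C)=C)(C)CC#C | intermediate
9 | 2,4-dibromo-6-[(3R)-2,3-dimethylhex-1-en-5-yn-3-yl]-3-methylphenyl acetate | CC(=O)Oc1c(Br)c(C)c(Br)cc1[C@](C(C)=C)(C)CC#C | intermediate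
10 | (triphenylphosphine)gold carbene at C4 of the 2-aryl-1,2-dimethylbicyclo[3.1.0]hexane (configuration as in 11), bis(trifluoromethylsulfonyl)amide salt, formed in the flask | CC(=O)Oc1c(Br)c(C)c(Br)cc1[C@]2(C)CC(=[Au][P+](c4ccccc4)(c5ccccc5)c6ccccc6)[C@@H]3C[C@@]32C.[N-](S(=O)(=O)C(F)(F)F)S(=O)(=O)C(F)(F)F | intermediate
11 | 2,4-dibromo-6-[(1S,2R,5S)-1,2-dimethylbicyclo[3.1.0]hex-3-en-2-yl]-3-methylphenyl acetate (aryl cis to the cyclopropane CH2) | CC(=O)Oc1c(Br)c(C)c(Br)cc1[C@]2(C)C=C[C@@H]3C[C@@]32C | intermediate
12 | 2,4-dibromo-6-[(1S,2R,5S)-1,2-dimethylbicyclo[3.1.0]hex-3-en-2-yl]-3-methylphenol, formed in the flask | Oc1c(Br)c(C)c(Br)cc1[C@]2(C)C=C[C@@H]3C[C@@]32C | intermediate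
13 | 2,4-dibromo-6-[(1S,2R,5R)-1,2-dimethylbicyclo[3.1.0]hexan-2-yl]-3-methylphenol | Cc1c(Br)cc([C@]2(C)CC[C@@H]3C[C@@]32C)c(O)c1Br | target

**Step count and risks**

Total step count: 7. Longest linear sequence: 7 (fully linear from 1).

Steps most likely to fail:

1. Step 3 (proposed new method). The copper alkenyl may fail to transfer to the hindered, doubly β-substituted lactone or may transfer with poor face discrimination; methyl transfer from aluminium or collapse of the aluminium enolate may also compete. Fallback, setting out from 4 and coming back at 8: a stoichiometric achiral cuprate addition (isopropenylmagnesium bromide, CuBr·SMe2, Me3SiCl, THF, −40 °C) would give racemic 6,8-dibromo-4,7-dimethyl-4-(prop-1-en-2-yl)-3,4-dihydro-2H-chromen-2-one F1. The reduction–homologation of step 4 would then give racemic 2,4-dibromo-6-(2,3-dimethylhex-1-en-5-yn-3-yl)-3-methylphenol F2. (S)-1-Phenylethyl isocyanate (Et3N, CH2Cl2) would convert it into 2,4-dibromo-6-[(3R)-2,3-dimethylhex-1-en-5-yn-3-yl]-3-methylphenyl N-[(1S)-1-phenylethyl]carbamate F3 and the diastereomeric 2,4-dibromo-6-[(3S)-2,3-dimethylhex-1-en-5-yn-3-yl]-3-methylphenyl N-[(1S)-1-phenylethyl]carbamate F4, to be separated by chromatography or crystallisation. Methanolysis of F3 (K2CO3, MeOH) would return 8 as a single enantiomer.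

2. Step 6 (key step). The alkene may be attacked on the other face, which would put the arene trans to the cyclopropane CH2, or the carbenoid may be diverted into six-membered ring products. Fallback, setting out from 9 and coming back at 13, with the face enforced by zinc phenoxide delivery: anti-Markovnikov hydration of the alkyne (CpRu(MeCN)3PF6, 5,5′-bis(trifluoromethyl)-2,2′-bipyridine, NMP/H2O) would give 2,4-dibromo-6-[(3R)-2,3-dimethyl-6-oxohex-1-en-3-yl]-3-methylphenyl acetate F5. Methylenation (Zn, CH2Br2, TiCl4, THF) would give 2,4-dibromo-6-[(3R)-2,3-dimethylhepta-1,6-dien-3-yl]-3-methylphenyl acetate F6. Ring-closing metathesis (second-generation Grubbs catalyst, CH2Cl2, 40 °C) would give 2,4-dibromo-6-[(1R)-1,2-dimethylcyclopent-2-en-1-yl]-3-methylphenyl acetate F7. Methanolysis (K2CO3, MeOH) would give 2,4-dibromo-6-[(1R)-1,2-dimethylcyclopent-2-en-1-yl]-3-methylphenol F8. Simmons–Smith cyclopropanation (Et2Zn, CH2I2, CH2Cl2, 0 °C) would then deliver CH2 to the alkene face that carries the arene and give 13.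

3. Step 4. The aluminium hemiacetal may collapse with loss of the good phenoxide leaving group and take up a second hydride (over-reduction), or the ring-closed lactol may be slow to react as the aldehyde. Fallback, setting out from 6 and coming back at 8: aminolysis of the lactone (MeNHOMe·HCl, AlMe3, CH2Cl2) would give (3R)-3-(3,5-dibromo-2-hydroxy-4-methylphenyl)-N-methoxy-N,3,4-trimethylpent-4-enamide F9. Silylation (t-BuMe2SiOTf, 2,6-lutidine) would give (3R)-3-[3,5-dibromo-2-(tert-butyldimethylsilyloxy)-4-methylphenyl]-N-methoxy-N,3,4-trimethylpent-4-enamide F10. Reduction (i-Bu2AlH, THF, −78 °C), which stops at the chelated adduct, would give (3R)-3-[3,5-dibromo-2-(tert-butyldimethylsilyloxy)-4-methylphenyl]-3,4-dimethylpent-4-enal F11, which cannot close to a lactol. Ohira–Bestmann homologation would give tert-butyl{2,4-dibromo-6-[(3R)-2,3-dimethylhex-1-en-5-yn-3-yl]-3-methylphenoxy}dimethylsilane F12, and Bu4NF (THF, 0 °C) would return 8.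

Further compounds
F1 | step 3 | racemic 6,8-dibromo-4,7-dimethyl-4-(prop-1-en-2-yl)-3,4-dihydro-2H-chromen-2-one | O=C1CC(C)(C(C)=C)c2cc(Br)c(C)c(Br)c2O1
F2 | step 3 | racemic 2,4-dibromo-6-(2,3-dimethylhex-1-en-5-yn-3-yl)-3-methylphenol | Oc1c(Br)c(C)c(Br)cc1C(C(C)=C)(C)CC#C
F3 | step 3 | 2,4-dibromo-6-[(3R)-2,3-dimethylhex-1-en-5-yn-3-yl]-3-methylphenyl N-[(1S)-1-phenylethyl]carbamate | C[C@H](NC(=O)Oc1c(Br)c(C)c(Br)cc1[C@](C(C)=C)(C)CC#C)c1ccccc1
F4 | step 3 | 2,4-dibromo-6-[(3S)-2,3-dimethylhex-1-en-5-yn-3-yl]-3-methylphenyl N-[(1S)-1-phenylethyl]carbamate | C[C@H](NC(=O)Oc1c(Br)c(C)c(Br)cc1[C@@](C(C)=C)(C)CC#C)c1ccccc1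
F5 | step 6 | 2,4-dibromo-6-[(3R)-2,3-dimethyl-6-oxohex-1-en-3-yl]-3-methylphenyl acetate | CC(=O)Oc1c(Br)c(C)c(Br)cc1[C@](C(C)=C)(C)CCC=O
F6 | step 6 | 2,4-dibromo-6-[(3R)-2,3-dimethylhepta-1,6-dien-3-yl]-3-methylphenyl acetate | CC(=O)Oc1c(Br)c(C)c(Br)cc1[C@](C(C)=C)(C)CCC=C
F7 | step 6 | 2,4-dibromo-6-[(1R)-1,2-dimethylcyclopent-2-en-1-yl]-3-methylphenyl acetate | CC(=O)Oc1c(Br)c(C)c(Br)cc1[C@]2(C)CCC=C2C
F8 | step 6 | 2,4-dibromo-6-[(1R)-1,2-dimethylcyclopent-2-en-1-yl]-3-methylphenol | Oc1c(Br)c(C)c(Br)cc1[C@]2(C)CCC=C2C
F9 | step 4 | (3R)-3-(3,5-dibromo-2-hydroxy-4-methylphenyl)-N-methoxy-N,3,4-trimethylpent-4-enamide | CON(C)C(=O)C[C@](C)(C(C)=C)c1cc(Br)c(C)c(Br)c1O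
F10 | step 4 | (3R)-3-[3,5-dibromo-2-(tert-butyldimethylsilyloxy)-4-methylphenyl]-N-methoxy-N,3,4-trimethylpent-4-enamide | CON(C)C(=O)C[C@](C)(C(C)=C)c1cc(Br)c(C)c(Br)c1O[Si](C)(C)C(C)(C)C
F11 | step 4 | (3R)-3-[3,5-dibromo-2-(tert-butyldimethylsilyloxy)-4-methylphenyl]-3,4-dimethylpent-4-enal | O=CC[C@](C)(C(C)=C)c1cc(Br)c(C)c(Br)c1O[Si](C)(C)C(C)(C)C
F12 | step 4 | tert-butyl{2,4-dibromo-6-[(3R)-2,3-dimethylhex-1-en-5-yn-3-yl]-3-methylphenoxy}dimethylsilane | CC(C)(C)[Si](C)(C)Oc1c(Br)c(C)c(Br)cc1[C@](C(C)=C)(C)CC#C
A1 | direct plan | 2,3-dimethylcyclopent-2-en-1-one | CC1=C(C)C(=O)CC1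
A2 | direct plan | (R)-2,3-dimethylcyclopent-2-en-1-ol | O[C@@H]1CCC(C)=C1C
A3 | direct plan | 4-bromo-3-methylphenol | Cc1cc(O)ccc1Br
A4 | direct plan | 4-bromo-3-methylphenyl (S)-2,3-dimethylcyclopent-2-en-1-yl ether | Cc1cc(O[C@H]2CCC(C)=C2C)ccc1Br
A5 | direct plan | (R)-4-bromo-2-(1,2-dimethylcyclopent-2-en-1-yl)-5-methylphenol | Cc1cc(O)c(cc1Br)[C@]2(C)CCC=C2C
A6 | direct plan | 4-bromo-2-[(1S,2R,5R)-1,2-dimethylbicyclo[3.1.0]hexan-2-yl]-5-methylphenol | Cc1cc(O)c(cc1Br)[C@]2(C)CC[C@@H]3C[C@@]32C
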